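The numbers were drawn at random within sensible limits; the result is computed.

A level of 1.42 mM of protic impurity is the number we carry through this flask: in our reckoning it marks where the quench and the chain take starting material equally fast.

| flask | starting material | reagent | protic impurity | initiator | time |
|---|---|---|---|---|---|
| summer | 0.0050 M | 1.10 equiv | 3.20 mM | 5 mol% | 40 s |
| winter | 0.0050 M | 1.10 equiv | 2.50 mM | 5 mol% | 40 s |

    initiator → 2 initiating radical (k1 = 0.018 s⁻¹)
    starting material + initiating radical → capped initiator + first chain carrier (k2 = 5.1 × 10⁶ L mol⁻¹ s⁻¹)
    reagent + first chain carrier → target + second chain carrier (k3 = 94000 L mol⁻¹ s⁻¹)
    starting material + second chain carrier → by-product + first chain carrier (k4 = 1.5 × 10⁵ L mol⁻¹ s⁻¹)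
    first chain carrier → ended carrier (k5 = 1.4 s⁻¹)
    2 first chain carrier → ended chains A (k6 = 1.3 × 10⁶ L mol⁻¹ s⁻¹)
    2 second chain carrier → ended chains B (k7 = 6.6 × 10⁶ L mol⁻¹ s⁻¹)
    starting material + protic impurity → quenched substrate (k8 = 87 L mol⁻¹ s⁻¹)
    target → over-reaction product (k9 = 0.056 s⁻¹)

1. which of these there is most of at the end, counted by the starting material in it, summer (over-reaction product / target / starting material / first chain carrier)
2. which of these there is most of at the end, counted by the starting material in it, winter (over-reaction product / target / starting material / first chain carrier)
3. the largest of these amounts at the end, in percent of the starting material charged, summer
4. the largest of these amounts at the end, in percent of the starting material charged, winter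

- percent here means starting material units held: one ended chains A counts as two
- where a step has two of a species, its rate is k times that concentration squared, and two are used at each turn
- run time (summer): 40 s

1. We balance initiation against ended chains B, taken as the ending step, with initiator as charged. This puts second chain carrier near 8.26 × 10⁻⁷ M, so the chain removes starting material with a pseudo-first-order constant of 0.124 s⁻¹. The balance level is the protic impurity concentration at which the quench has that same constant.

2. Taking the carrier at that level from the start, our summer curve of starting material begins by falling at 2.01 mM s⁻¹, and the quench carries 69.2% of that slope.

3. Dividing the two rates, with the chain constant held, gives a logarithmic law: starting material used equals impurity used plus the balance level times ln(impurity charged / impurity left). In our summer curve the impurity therefore crosses the balance level, the knee, with 2.07 mM of starting material left.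

4. We take the curve to end where starting material reaches zero. We solve the law there by taking geometric means of guess and answer, twice, starting from the balance level. Impurity ends near 0.619 mM in summer and 0.383 mM in winter. In this reckoning the chain thus makes target from 48.4% of the charge in summer and 57.7% in winter.

5. We date that target at the chain's half-life, 5.60 s, so 14.6% of it survives to the end. Our reckoning gives over-reaction product at 41.3% in summer, and over-reaction product at 49.3% in winter.

The forecast names over-reaction product in summer at 40.4% and over-reaction product in winter at 47.8%, holding that “Over-reaction product therefore dominates”. Our winter figure stands 1.5 percentage points higher.

The simulation gives over-reaction product at 39.3% in summer, with target at 7.11%, and over-reaction product at 46.2% in winter, with target at 9.14%.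

At 1.58 s in the summer flask, the half-life of starting material by the quench is 4.3 s, shorter than the 6.6 s by the chain step. At the end, the protic impurity left is 0.534 mM, below the balance level, and quenched substrate stands at 53.3%.

In the neighbour flask, summer's recipe on 0.0030 M of starting material, the balance level is 1.10 mM. The same reckoning leaves 1.24 mM of impurity and gives 29.2% over-reaction product. The computed flask holds 28.1%, with 37% of its impurity left.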